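**Amounts first.** The amount of G in these flasks depends on how much D each portion of Q meets.

| flask | Q | D | remark | time |
|---|---|---|---|---|
| gamma | 0.10 M | 3 equiv | run made earlier |  |
| epsilon | 0.050 M | 3 equiv | run made earlier |  |
| zeta | 0.20 M | 3 equiv | run made earlier |  |
| midnight | 0.10 M (fed, over 25 min) | 3.00 equiv | all else is in the flask from the start; the feed brings no volume worth counting | 4.0 h |
| autumn | 0.10 M | 3.00 equiv (fed, over 1.5 h) | all else is in the flask from the start; the feed brings no volume worth counting | 4.0 h |
| summer | 0.10 M (fed, over 1.5 h) | 3.00 equiv | all else is in the flask from the start; the feed brings no volume worth counting | 4.0 h |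
| noon | 0.10 M (in portions, 5, over 1.5 h) | 3.00 equiv | first portion at the start, last at 1.5 h | 4.0 h |
| dawn | 0.10 M | 3.00 equiv | everything together at the start | 4.0 h |

- gamma (time / h: G / %, Q / %): 0.667: 19, 78; 1.33: 31, 63; 2.00: 34, 60; 2.50: 36, 55
- epsilon (time / h: G / %, Q / %): 0.833: 13, 85; 1.50: 16, 78; 2.50: 21, 71; 3.00: 21, 68
- zeta (time / h: G / %, Q / %): 0.250: 16, 85; 0.667: 33, 64; 1.33: 46, 49; 3.00: 56, 37

(standard deviation of a reading: 1.5 percentage points)

- the numbers in the tables scatter with a standard deviation of 1.5 percentage points
- steps thought possible: Q <-> J; D -> Z; Q + D -> G + X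

- the best flask by amount of G, in percent of the Q charged; "all alike" if 1.5 percentage points covers them all (midnight / autumn / summer / noon / dawn / all alike)
- amount of G at the end, in percent of the Q charged, midnight
- amount of G at the end, in percent of the Q charged, autumn
- amount of G at the end, in percent of the Q charged, summer
- amount of G at the end, in percent of the Q charged, noon
- amount of G at the end, in percent of the Q charged, dawn

**My measure.** I worked with the fraction of Q not made into G. I defined the reach A as minus the natural logarithm of that fraction. With D charged at 3.00 equiv, I treated Q as going to G pseudo-first-order, so that in my reckoning A adds up with [D] over time.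

**Charge level.** By hand, at a fixed lifetime of D, A follows the D charged, and so follows Q at fixed equivalents. The last readings, taken at 3.00 h, 2.50 h and 3.00 h, put A per molar of Q at 4.71 L mol⁻¹ in epsilon, 4.46 L mol⁻¹ in gamma and 4.10 L mol⁻¹ in zeta.

**Reaction time.** Gamma is dawn's recipe read early. Its first reading gives A rising on average at 0.316 h⁻¹ up to that time. G in gamma then went from 34% to 36%, a step close to the scatter of 1.5 percentage points, with Q still at 55%, which I read as D dying by D → Z. The last A, 0.446, over that rate gives a rough lifetime L for D of 1.41 h, as a reading of gamma. Allowing for the D still alive at that reading, the whole reach of gamma's charge, A∞, is 0.538. Dawn has the same charges, so by 4.0 h I reckoned it to reach A = 0.506, and I expected G at 39.7%.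

**Feeding Q.** Q entering at time τ meets A∞ scaled by the exponential of −τ/L, less the tail beyond 4.0 h. Averaged over arrivals, this gave me midnight 35.2%, summer 25.9% and noon 26.5%.

**Feeding D.** Late D has less time to live before 4.0 h, so I put autumn at 38.2%, less than my figure for dawn.

**The forecast.** The forecast gave dawn 38%, midnight 34%, summer 25%, noon 25.5% and autumn 35%, an autumn lower than mine, and concluded: "Dawn is best, narrowly."

**The flask.** Dawn gave 39.5%, more than any other flask, with autumn at 36.7%, midnight 35.7%, noon 27.6% and summer 27.3%. At 4.00 h dawn still held D at 7.19% of its charge. The equations were: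

    Q ⇌ J (K = 15.0, k = 1.40 × 10⁻⁵ s⁻¹)
    D → Z (k = 1.60 × 10⁻⁴ s⁻¹)
    Q + D → G + X (k = 3.60 × 10⁻⁴ L mol⁻¹ s⁻¹)

Dawn's own A comes to 0.503, against my 0.506. For a neighbour of dawn charged with 0.060 M of Q at the same equivalents, A∞ scales to 0.323, which by 4.0 h makes G 26.2%; that flask gave 27.0%.

All runs were generated by integration with made-up constants.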